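The flavone is disconnected at C4–C4a and O1–C8a. Ring A is treated as a latent cyclohexane-1,3-dione: C5 and C8a are its two carbonyl carbons and C4a the carbon between them. Ring A therefore stays at the cyclohexenone level through the annulation, and C6, then α to the C5 ketone, takes up oxygen by enolate chemistry before aromatisation. In one operation an aroylketene, released by heating the acyl Meldrum's acid of 2,3,5,6-tetramethoxybenzoic acid, is trapped by 3-morpholinocyclohex-2-en-1-one, closing pyranone ring C with ring B already attached. The precursors are an aroyl Meldrum's acid and a tertiary enaminone. C6 silyloxylation, DDQ aromatisation and one desilylative double methylation finish the route.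

Key step: step 4

Remark: flavone numbering (O1, C2, C3, C4, C4a, C5 to C8, C8a; ring B primed) is used for all bicyclic compounds. Compound 15 is racemic at C6, and this stereocentre disappears in step 6; the target has none.

Step 1
Reactants: 1 1,2,4,5-tetramethoxybenzene
Product: 3 2,3,5,6-tetramethoxybenzoic acid, via aryllithium 2 (not isolated)
Conditions: n-BuLi, TMEDA, THF, 0 °C → rt; CO2, −78 °C → rt; aq. HCl
Reagents that add atoms: carbon dioxide, O=C=O
Why: Directed ortho-metalation should be clean because each ring C–H of 1 lies between two methoxy groups and both are equivalent by symmetry, so a single aryllithium forms and is carboxylated by CO2.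

Step 2
Reactants: 3 2,3,5,6-tetramethoxybenzoic acid; 4 Meldrum's acid (2,2-dimethyl-1,3-dioxane-4,6-dione)
Product: 6 5-[hydroxy(2,3,5,6-tetramethoxyphenyl)methylidene]-2,2-dimethyl-1,3-dioxane-4,6-dione, via acid chloride 5 (not isolated)
Conditions: (COCl)2, cat. DMF, CH2Cl2, 0 °C → rt; evaporate; then 4, DMAP (2.2 equiv), CH2Cl2, 0 °C → rt; 1 M HCl wash
Reagents that add atoms: none
Why: Acid chloride formation followed by DMAP-mediated C-acylation of Meldrum's acid is standard for aroyl Meldrum's acids, and the acid chloride is preferred over carbodiimide activation because the carboxyl group is flanked by two methoxy groups.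

Step 3
Reactants: 7 cyclohexane-1,3-dione; 8 morpholine
Product: 9 3-(morpholin-4-yl)cyclohex-2-en-1-one
Conditions: cat. TsOH, toluene, reflux, Dean–Stark trap
Reagents that add atoms: none
Why: Condensation of a cyclic 1,3-diketone with a secondary amine under azeotropic removal of water should give the vinylogous amide (enaminone formation).

Step 4
Reactants: 6 5-[hydroxy(2,3,5,6-tetramethoxyphenyl)methylidene]-2,2-dimethyl-1,3-dioxane-4,6-dione; 9 3-(morpholin-4-yl)cyclohex-2-en-1-one
Product: 12 2-(2,3,5,6-tetramethoxyphenyl)-7,8-dihydro-4H-chromene-4,5(6H)-dione, via aroylketene 10 (not isolated), via C-acylated enaminone 11 (not isolated)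
Conditions: 6 (2 equiv, added in portions), toluene, reflux (110 °C); 1 M HCl wash
Reagents that add atoms: none
Why: Heating 6 should trigger a retro-[4+2] loss of acetone and CO2 to aroylketene 10; C2 of enaminone 9, the nucleophilic carbon of the vinylogous amide, adds to the ketene carbon (C4–C4a) to give 11, whose aroyl enol oxygen then attacks the morpholine-bearing carbon and expels morpholine (O1–C8a). The closest known reaction type is the acylketene–enamine annulation to 4-pyranones, a formal hetero-[4+2] cycloaddition followed by amine elimination. Ring C closes by a 6-exo-trig addition of the enol oxygen to the iminium carbon of the zwitterionic vinylogous amide (an oxa-Michael addition–elimination), and pyranone formation makes the closure irreversible once the amine has left. No stereocentre is formed. The step needs acylation at carbon and one orientation: the tertiary nitrogen of 9 has no N–H, so only C-acylation is productive and no pyridone can arise, and the polarity of the ketene fixes its sp carbon as C4 and the aroyl carbon as C2. The second equivalent of 6 allows for aroylketene intercepted by the liberated morpholine.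

Step 5
Reactants: 12 2-(2,3,5,6-tetramethoxyphenyl)-7,8-dihydro-4H-chromene-4,5(6H)-dione
Product: 15 rac-6-[(tert-butyldimethylsilyl)oxy]-2-(2,3,5,6-tetramethoxyphenyl)-7,8-dihydro-4H-chromene-4,5(6H)-dione, via lithium enolate 13 (not isolated), via silyl dienol ether 14 (not isolated)
Conditions: LiN(iPr)2, THF, −78 °C (12 added to the base); TBSOTf, −78 °C; then mCPBA, NaHCO3, CH2Cl2, −20 → 0 °C
Reagents that add atoms: tert-butyldimethylsilyl triflate, CC(C)(C)[Si](C)(C)OS(=O)(=O)C(F)(F)F; mCPBA, O=C(OO)c1cccc(Cl)c1
Why: Kinetic deprotonation of the vinylogous ester in ring A by a hindered lithium amide at −78 °C should remove a C6 proton (the α′ regiochemistry known from Stork–Danheiser alkylations) rather than a C8 proton, O-silylation gives 2-silyloxydiene 14, and Rubottom oxidation (epoxidation of the enol ether, ring opening and 1,4-silyl shift) should deliver the α-silyloxy ketone, the silyl enol ether being far more reactive towards the peracid than ring B or the pyranone; the new C6 stereocentre is set without control, as a racemate, and is erased in step 6.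

Step 6
Reactants: 15 rac-6-[(tert-butyldimethylsilyl)oxy]-2-(2,3,5,6-tetramethoxyphenyl)-7,8-dihydro-4H-chromene-4,5(6H)-dione
Product: 16 6-[(tert-butyldimethylsilyl)oxy]-5-hydroxy-2-(2,3,5,6-tetramethoxyphenyl)-4H-chromen-4-one
Conditions: DDQ (1.2 equiv), 1,4-dioxane, reflux
Reagents that add atoms: none
Why: Quinone dehydrogenation of a cyclohexenone to a phenol should apply: DDQ abstracts hydride from the dienol of ring A and tautomerisation gives the aromatic ring with the 5-OH hydrogen-bonded to the C4 carbonyl; because the C6 oxygen stays silylated no free catechol is offered to the oxidant, ring B has no benzylic C–H to lose, and halogen-based aromatisations are avoided since C4′–H of ring B lies between two methoxy groups.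

Step 7
Reactants: 16 6-[(tert-butyldimethylsilyl)oxy]-5-hydroxy-2-(2,3,5,6-tetramethoxyphenyl)-4H-chromen-4-one
Product: 18 5,6-dimethoxy-2-(2,3,5,6-tetramethoxyphenyl)-4H-chromen-4-one (5,6,2',3',5',6'-hexamethoxyflavone), via 5-hydroxy-6-methoxyflavone 17 (not isolated)
Conditions: CsF, K2CO3, MeI (excess), DMF, N2, rt → 50 °C
Reagents that add atoms: iodomethane, CI
Why: Fluoride should cleave the aryl silyl ether to the C6 phenoxide, which is methylated at once (Williamson ether synthesis) to 17, and carbonate with excess MeI in warm DMF then methylates the chelated 5-OH, so that a free catechol never accumulates.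

Compound list
1 | 1,2,4,5-tetramethoxybenzene | COc1cc(OC)c(OC)cc1OC | starting material
2 | (2,3,5,6-tetramethoxyphenyl)lithium | [Li]c1c(OC)c(OC)cc(OC)c1OC | intermediate (not isolated)
3 | 2,3,5,6-tetramethoxybenzoic acid | OC(=O)c1c(OC)c(OC)cc(OC)c1OC | intermediate
4 | Meldrum's acid (2,2-dimethyl-1,3-dioxane-4,6-dione) | CC1(C)OC(=O)CC(=O)O1 | starting material
5 | 2,3,5,6-tetramethoxybenzoyl chloride | O=C(Cl)c1c(OC)c(OC)cc(OC)c1OC | intermediate (not isolated)
6 | 5-[hydroxy(2,3,5,6-tetramethoxyphenyl)methylidene]-2,2-dimethyl-1,3-dioxane-4,6-dione | CC1(C)OC(=O)C(=C(O)c2c(OC)c(OC)cc(OC)c2OC)C(=O)O1 | intermediate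
7 | cyclohexane-1,3-dione | O=C1CCCC(=O)C1 | starting material
8 | morpholine | C1COCCN1 | starting material
9 | 3-(morpholin-4-yl)cyclohex-2-en-1-one | O=C1C=C(N2CCOCC2)CCC1 | intermediate
10 | 3-oxo-3-(2,3,5,6-tetramethoxyphenyl)prop-1-en-1-one (aroylketene) | O=C=CC(=O)c1c(OC)c(OC)cc(OC)c1OC | intermediate (not isolated)
11 | 1-[2-(morpholin-4-yl)-6-oxocyclohex-1-en-1-yl]-3-(2,3,5,6-tetramethoxyphenyl)propane-1,3-dione | O=C1CCCC(N2CCOCC2)=C1C(=O)CC(=O)c1c(OC)c(OC)cc(OC)c1OC | intermediate (not isolated)
12 | 2-(2,3,5,6-tetramethoxyphenyl)-7,8-dihydro-4H-chromene-4,5(6H)-dione | O=C1CCCc2oc(-c3c(OC)c(OC)cc(OC)c3OC)cc(=O)c12 | intermediate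
13 | lithium 4-oxo-2-(2,3,5,6-tetramethoxyphenyl)-7,8-dihydro-4H-chromen-5-olate (C5–C6 enolate) | [Li]OC1=CCCc2oc(-c3c(OC)c(OC)cc(OC)c3OC)cc(=O)c12 | intermediate (not isolated)
14 | 5-[(tert-butyldimethylsilyl)oxy]-2-(2,3,5,6-tetramethoxyphenyl)-7,8-dihydro-4H-chromen-4-one | CC(C)(C)[Si](C)(C)OC1=CCCc2oc(-c3c(OC)c(OC)cc(OC)c3OC)cc(=O)c12 | intermediate (not isolated)
15 | rac-6-[(tert-butyldimethylsilyl)oxy]-2-(2,3,5,6-tetramethoxyphenyl)-7,8-dihydro-4H-chromene-4,5(6H)-dione | CC(C)(C)[Si](C)(C)OC1CCc2oc(-c3c(OC)c(OC)cc(OC)c3OC)cc(=O)c2C1=O | intermediate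
16 | 6-[(tert-butyldimethylsilyl)oxy]-5-hydroxy-2-(2,3,5,6-tetramethoxyphenyl)-4H-chromen-4-one | CC(C)(C)[Si](C)(C)Oc1ccc2oc(-c3c(OC)c(OC)cc(OC)c3OC)cc(=O)c2c1O | intermediate
17 | 5-hydroxy-6-methoxy-2-(2,3,5,6-tetramethoxyphenyl)-4H-chromen-4-one | COc1ccc2oc(-c3c(OC)c(OC)cc(OC)c3OC)cc(=O)c2c1O | intermediate (not isolated)
18 | 5,6-dimethoxy-2-(2,3,5,6-tetramethoxyphenyl)-4H-chromen-4-one (5,6,2',3',5',6'-hexamethoxyflavone) | COc1cc(OC)c(OC)c(-c2cc(=O)c3c(OC)c(OC)ccc3o2)c1OC | target

Total step count: 7. Longest linear sequence: 6 steps (steps 1, 2, 4, 5, 6, 7 from compound 1); step 3 is a one-step branch.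

Steps most likely to fail

Step 5. Removal of a C8 proton, which is vinylogous to both carbonyl groups, may compete with removal of a C6 proton, or the enolates may equilibrate by proton transfer, so that oxygen is delivered to the wrong carbon. The silyl group may also be lost during the peracid stage. The fallback installs the C6 oxygen on the small ring before the annulation, where only one ketone directs the deprotonation. It sets out from 9 and comes back to the route at 17. Kinetic deprotonation of 9 with LiN(iPr)2 (THF, −78 °C) at C6 and oxidation of the enolate with (camphorsulfonyl)oxaziridine should give rac-6-hydroxy-3-(morpholin-4-yl)cyclohex-2-en-1-one F1. O-Methylation with NaH and MeI (THF, 0 °C) should give rac-6-methoxy-3-(morpholin-4-yl)cyclohex-2-en-1-one F2. Annulation of F2 with 6 under the conditions of step 4 should give rac-6-methoxy-2-(2,3,5,6-tetramethoxyphenyl)-7,8-dihydro-4H-chromene-4,5(6H)-dione F3. DDQ in refluxing dioxane should aromatise ring A of F3 to 17, which K2CO3 and MeI in DMF convert to 18 as in step 7.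

Step 4. The liberated morpholine, or ketene dimerisation, may consume the aroylketene faster than the weakly nucleophilic push–pull enaminone is C-acylated, and loss of morpholine from the adduct may stall. The fallback builds ring C by condensation and oxidative cyclisation instead of ketene capture. It sets out from 2 (generated from 1 as in step 1) and comes back at 12. Quenching 2 with DMF should give 2,3,5,6-tetramethoxybenzaldehyde F4. Condensation of F4 with commercial 2-acetylcyclohexane-1,3-dione at the acetyl methyl group (pyrrolidine, AcOH, toluene, reflux) should give 3-hydroxy-2-[(2E)-3-(2,3,5,6-tetramethoxyphenyl)prop-2-enoyl]cyclohex-2-en-1-one F5. Acid-promoted 6-endo-trig oxa-Michael closure (TFA, CH2Cl2) should give rac-2-(2,3,5,6-tetramethoxyphenyl)-2,3,7,8-tetrahydro-4H-chromene-4,5(6H)-dione F6. DDQ (1 equiv, dioxane, 80 °C) should dehydrogenate C2–C3 of F6 to give 12.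

Step 6. Enolisation of the hindered α-silyloxy ketone may be slow, so that hydride abstraction stalls. Alternatively the silyl ether may be cleaved by the acidic hydroquinone, after which the liberated catechol would be oxidised further. The fallback aromatises by selenoxide elimination without a quinone oxidant. It sets out from 15 and comes back at 16. Deprotonation with LiN(SiMe3)2 (THF, −78 → −20 °C) and trapping with PhSeCl should give 6-[(tert-butyldimethylsilyl)oxy]-8-(phenylselanyl)-2-(2,3,5,6-tetramethoxyphenyl)-7,8-dihydro-4H-chromene-4,5(6H)-dione F7. A C6 selenide would serve equally, since both eliminate towards C7. Oxidation with H2O2 and pyridine (CH2Cl2, 0 °C) should cause syn-elimination of the selenoxide, and tautomerisation of the resulting dienone gives 16.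

Further compounds
F1 | step 5 | rac-6-hydroxy-3-(morpholin-4-yl)cyclohex-2-en-1-one | O=C1C=C(N2CCOCC2)CCC1O
F2 | step 5 | rac-6-methoxy-3-(morpholin-4-yl)cyclohex-2-en-1-one | COC1CCC(N2CCOCC2)=CC1=O
F3 | step 5 | rac-6-methoxy-2-(2,3,5,6-tetramethoxyphenyl)-7,8-dihydro-4H-chromene-4,5(6H)-dione | COC1CCc2oc(-c3c(OC)c(OC)cc(OC)c3OC)cc(=O)c2C1=O
F4 | step 4 | 2,3,5,6-tetramethoxybenzaldehyde | O=Cc1c(OC)c(OC)cc(OC)c1OC
F5 | step 4 | 3-hydroxy-2-[(2E)-3-(2,3,5,6-tetramethoxyphenyl)prop-2-enoyl]cyclohex-2-en-1-one | O=C1CCCC(O)=C1C(=O)/C=C/c1c(OC)c(OC)cc(OC)c1OC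
F6 | step 4 | rac-2-(2,3,5,6-tetramethoxyphenyl)-2,3,7,8-tetrahydro-4H-chromene-4,5(6H)-dione | O=C1CCCC2=C1C(=O)CC(c1c(OC)c(OC)cc(OC)c1OC)O2
F7 | step 6 | 6-[(tert-butyldimethylsilyl)oxy]-8-(phenylselanyl)-2-(2,3,5,6-tetramethoxyphenyl)-7,8-dihydro-4H-chromene-4,5(6H)-dione (diastereomer mixture) | CC(C)(C)[Si](C)(C)OC1CC([Se]c2ccccc2)c2oc(-c3c(OC)c(OC)cc(OC)c3OC)cc(=O)c2C1=O
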